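**Retrosynthetic overview**
- The plan rests on ring A: O5 and O8 are para, O7 lies between C6–H and C8, and O1 sits on C8a. A 3-isopropoxy-4-methoxycyclobutenone annulated onto the O1–C8a=C4a enol ether of ring C delivers exactly this pattern.
- Key disconnection C4a–C5: the chroman-5-ol comes from a 4-(dihydropyran-6-yl)cyclobutenone by thermal 4π opening and 6π closure. The cyclobutenone comes from a C6-lithiated dihydropyran, isopropyl semisquarate and methyl triflate.
- Ring C is made as a glycal-like dihydropyran by hetero-Diels–Alder reaction of the silylated ring B aldehyde with a 1,4-dimethoxy-3-silyloxydiene, then 1,2-reduction and silylation.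
- Ring order: B (from 2,4-dihydroxybenzaldehyde), then C (cycloaddition), then A (electrocyclic cascade). Endgame: DDQ oxidation at C4, C2–C3 dehydrogenation, desilylation, BCl3 de-isopropylation.

Key step: step 12

Remark on the chemistry: the target is achiral. C2, C3 and C4 of ring C and the quaternary cyclobutenone carbon are carried as racemic diastereomer mixtures and are all erased by step 15, so these SMILES carry no stereodescriptors. Ar = 5-methoxy-2,4-bis(triisopropylsilyloxy)phenyl.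

**Route**

Step 1
Reactants: 1 2,4-dihydroxybenzaldehyde
Product: 2 5-bromo-2,4-dihydroxybenzaldehyde
Conditions: Br2 (1.0 equiv), AcOH, rt
Reagents that add atoms: bromine, BrBr
Why: Electrophilic aromatic bromination should go to C5, para to the 2-OH and ortho to the 4-OH, because C3 is flanked by two oxygen substituents.

Step 2
Reactants: 2 5-bromo-2,4-dihydroxybenzaldehyde
Product: 3 2,4-dihydroxy-5-methoxybenzaldehyde
Conditions: NaOMe (excess), CuBr (cat.), MeOH–DMF, 110 °C; then aq. HCl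
Reagents that add atoms: sodium methoxide, C[O-].[Na+]
Why: Copper-mediated Ullmann-type methoxylation of an aryl bromide ortho to a phenoxide is the reaction type that converts 5-bromovanillin into syringaldehyde, and the aldehyde is deactivated as the bis-phenoxide.

Step 3
Reactants: 3 2,4-dihydroxy-5-methoxybenzaldehyde
Product: 4 5-methoxy-2,4-bis(triisopropylsilyloxy)benzaldehyde
Conditions: TIPSOTf, 2,6-lutidine, CH2Cl2, 0 °C → rt
Reagents that add atoms: triisopropylsilyl triflate, CC(C)[Si](OS(=O)(=O)C(F)(F)F)(C(C)C)C(C)C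
Why: The silyl triflate silylates both phenols, including the hydrogen-bonded 2-OH; bulky TIPS ethers are chosen because they neither direct nor easily suffer ortho-lithiation in step 11.

Step 4
Reactants: 5 N,2-dimethoxy-N-methylacetamide; 6 ethynylmagnesium bromide
Product: 7 1-methoxybut-3-yn-2-one
Conditions: THF, 0 °C; then cold aq. NaHSO4
Reagents that add atoms: none
Why: Ketone synthesis from an N-methoxy-N-methylamide: the chelated tetrahedral magnesium adduct persists until the acidic quench, so no over-addition occurs, and the cold acid quench keeps the liberated amine from adding to the ynone.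

Step 5
Reactants: 7 1-methoxybut-3-yn-2-one
Product: 8 (E)-1,4-dimethoxybut-3-en-2-one
Conditions: MeOH, DABCO (cat.), CH2Cl2, 0 °C → rt
Reagents that add atoms: methanol, CO
Why: Amine-catalysed conjugate addition of an alcohol to a terminal ynone should stop at the (E)-β-alkoxy enone.

Step 6
Reactants: 8 (E)-1,4-dimethoxybut-3-en-2-one
Product: 9 (1E,3Z)-1,4-dimethoxy-3-(trimethylsilyloxy)buta-1,3-diene
Conditions: TMSOTf, Et3N, Et2O, 0 °C
Reagents that add atoms: trimethylsilyl triflate, C[Si](C)(C)OS(=O)(=O)C(F)(F)F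
Why: Soft enolisation and O-silylation at the only enolisable position (the CH2OMe carbon) gives the 1-alkoxy-3-silyloxy diene; the enol-ether geometry is of no consequence.

Step 7
Reactants: 4 5-methoxy-2,4-bis(triisopropylsilyloxy)benzaldehyde; 9 (1E,3Z)-1,4-dimethoxy-3-(trimethylsilyloxy)buta-1,3-diene
Product: 11 2-Ar-3-methoxy-2,3-dihydro-4H-pyran-4-one (racemic cis/trans mixture), via silyloxy cycloadduct 10 (not isolated)
Conditions: ZnCl2 (1 equiv), THF, rt; then TFA, CH2Cl2, 0 °C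
Reagents that add atoms: none
Why: Lewis-acid-catalysed hetero-Diels–Alder cyclocondensation joins the aldehyde carbon to the methoxy-bearing diene terminus and the aldehyde oxygen to C1, and acid then unmasks the ketone and expels methanol to give the vinylogous ester; C2 and C3 form without control and are erased later.

Step 8
Reactants: 11 2-Ar-3-methoxy-2,3-dihydro-4H-pyran-4-one
Product: 12 2-Ar-3-methoxy-3,4-dihydro-2H-pyran-4-ol (diastereomer mixture)
Conditions: NaBH4, CeCl3·7H2O, MeOH, −78 → −20 °C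
Reagents that add atoms: none
Why: Luche reduction adds hydride 1,2 to the vinylogous ester carbonyl and gives the allylic alcohol without conjugate reduction; the new C4 centre forms as a mixture and is oxidised away in step 14.

Step 9
Reactants: 12 2-Ar-3-methoxy-3,4-dihydro-2H-pyran-4-ol
Product: 13 2-Ar-4-(tert-butyldimethylsilyloxy)-3-methoxy-3,4-dihydro-2H-pyran
Conditions: TBSCl, imidazole, DMF, rt
Reagents that add atoms: tert-butyldimethylsilyl chloride, CC(C)(C)[Si](C)(C)Cl
Why: Silylation of a secondary allylic alcohol under mildly basic conditions leaves the acid-sensitive enol ether untouched.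

Step 10
Reactants: 14 diisopropyl squarate
Product: 16 3-isopropoxycyclobut-3-ene-1,2-dione (isopropyl semisquarate), via hydroxycyclobutenone 15 (not isolated)
Conditions: LiAlH(OtBu)3, THF, −78 → 0 °C; then conc. aq. HCl (cat.), CH2Cl2, rt
Reagents that add atoms: water, O
Why: The bulky hydride reduces one carbonyl only, and acid then effects the known 1,3-carbonyl transposition of 4-hydroxy-2,3-dialkoxycyclobutenones (loss of the hydroxyl, capture of the cation by water at the alkoxy-bearing carbon, loss of isopropanol).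

Step 11
Reactants: 13 2-Ar-4-(tert-butyldimethylsilyloxy)-3-methoxy-3,4-dihydro-2H-pyran; 16 3-isopropoxycyclobut-3-ene-1,2-dione
Product: 19 4-[2-Ar-4-(tert-butyldimethylsilyloxy)-3-methoxy-3,4-dihydro-2H-pyran-6-yl]-3-isopropoxy-4-methoxycyclobut-2-en-1-one (diastereomer mixture), via 6-lithio dihydropyran 17 (not isolated), via lithium alkoxide 18 (not isolated)
Conditions: t-BuLi (1.3 equiv), THF, −78 → 0 °C; then 16 (1.5 equiv), THF, −78 °C; then MeOTf, −78 → 0 °C
Reagents that add atoms: methyl triflate, COS(=O)(=O)C(F)(F)F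
Why: The α-alkoxyvinyl C6–H of a silyl-protected glycal is the kinetically preferred site for t-BuLi (as in C1 lithiation of glycals), the vinyllithium adds 1,2 to the semisquarate carbonyl beside the isopropoxy-bearing carbon and not to the vinylogous ester carbonyl, and the tertiary alkoxide is capped in the same flask by methyl triflate; the quaternary carbon forms without control and is erased in step 12.

Step 12
Reactants: 19 4-[2-Ar-4-(tert-butyldimethylsilyloxy)-3-methoxy-3,4-dihydro-2H-pyran-6-yl]-3-isopropoxy-4-methoxycyclobut-2-en-1-one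
Product: 22 2-Ar-4-(tert-butyldimethylsilyloxy)-7-isopropoxy-3,8-dimethoxychroman-5-ol (racemic diastereomer mixture), via dienylketene 20 (not isolated), via cyclohexadienone 21 (not isolated)
Conditions: degassed toluene, 110 °C
Reagents that add atoms: none
Why: Thermal conrotatory 4π electrocyclic opening breaks the C1–C4 bond of the cyclobutenone and, because the C4 methoxy donor rotates outward, turns the dihydropyran C5=C6 bond inward to give the (Z)-dienylketene 20; thermal disrotatory 6π electrocyclisation then joins the electrophilic ketene carbon to the nucleophilic enol-ether β-carbon (future C4a), forming C4a–C5 and the six-membered ring A in cyclohexadienone 21, and a proton shift from C4a to oxygen gives phenol 22. The closest known reaction is the Moore rearrangement of 4-alkenyl-4-alkoxycyclobutenones, including adducts of lithiated cyclic enol ethers, to hydroquinone monoethers. No lasting stereocentre is created: C4a is sp3 only in 21 and is planarised on tautomerisation, and C2, C3 and C4 are spectators. The step needs torquoselectivity (alkenyl inward) and one regiochemical outcome; the first is secured by the preference of the C4 oxygen donor for outward rotation, the second by the constitution of 19 (H at C2, OiPr at C3, OMe at C4), so ring A should emerge with 5-OH free, C6–H, 7-OiPr, 8-OMe and O1 on C8a. Degassed solvent and short heating limit oxidation of the electron-rich phenol and loss of the benzylic silyloxy group.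

Step 13
Reactants: 22 2-Ar-4-(tert-butyldimethylsilyloxy)-7-isopropoxy-3,8-dimethoxychroman-5-ol
Product: 23 2-Ar-4,5-bis(tert-butyldimethylsilyloxy)-7-isopropoxy-3,8-dimethoxychroman
Conditions: TBSCl, imidazole, DMAP (cat.), DMF, rt
Reagents that add atoms: tert-butyldimethylsilyl chloride, CC(C)(C)[Si](C)(C)Cl
Why: Phenol silylation masks the hydroquinone-monoether motif (5-OH para to 8-OMe) against quinone formation in the two oxidations that follow.

Step 14
Reactants: 23 2-Ar-4,5-bis(tert-butyldimethylsilyloxy)-7-isopropoxy-3,8-dimethoxychroman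
Product: 24 2-Ar-5-(tert-butyldimethylsilyloxy)-7-isopropoxy-3,8-dimethoxychroman-4-one
Conditions: DDQ, CH2Cl2–pH 7 buffer, 0 °C → rt
Reagents that add atoms: none
Why: DDQ should abstract the C4 hydride, which is α to oxygen and benzylic to a ring with donors ortho (O1, 5-OSi) and para (7-OiPr), as in the oxidative cleavage of p-methoxybenzyl-type and benzylic silyl ethers; the silyloxycarbenium ion collapses with water to the ketone and the C4 centre is destroyed.

Step 15
Reactants: 24 2-Ar-5-(tert-butyldimethylsilyloxy)-7-isopropoxy-3,8-dimethoxychroman-4-one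
Product: 25 2-Ar-5-(tert-butyldimethylsilyloxy)-7-isopropoxy-3,8-dimethoxy-4H-chromen-4-one
Conditions: DDQ, 1,4-dioxane, 100 °C
Reagents that add atoms: none
Why: DDQ dehydrogenation of a flavanone to a flavone proceeds by enolisation toward C3 and hydride loss from the doubly activated C2–H, which erases C2 and C3; the 3-methoxy group makes the enol electron-rich, and adventitious loss of the labile 5-O-silyl group would converge in step 16.

Step 16
Reactants: 25 2-Ar-5-(tert-butyldimethylsilyloxy)-7-isopropoxy-3,8-dimethoxy-4H-chromen-4-one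
Product: 26 2-(2,4-dihydroxy-5-methoxyphenyl)-5-hydroxy-7-isopropoxy-3,8-dimethoxy-4H-chromen-4-one
Conditions: TBAF, AcOH, THF, 0 °C → rt
Reagents that add atoms: none
Why: Fluoride cleaves all three aryl silyl ethers through Si–F bond formation, and the acetic acid buffer keeps the flavone from base-induced ring opening.

Step 17
Reactants: 26 2-(2,4-dihydroxy-5-methoxyphenyl)-5-hydroxy-7-isopropoxy-3,8-dimethoxy-4H-chromen-4-one
Product: 27 5,7,2',4'-tetrahydroxy-3,8,5'-trimethoxyflavone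
Conditions: BCl3, CH2Cl2, −78 → 0 °C; then H2O
Reagents that add atoms: none
Why: BCl3 cleaves aryl isopropyl ethers (loss of the secondary alkyl group as 2-chloropropane) far faster than aryl methyl ethers at low temperature, so the 3-, 8- and 5'-methoxy groups should remain.

**Compound list**
1 | 2,4-dihydroxybenzaldehyde | O=Cc1ccc(O)cc1O | starting material
2 | 5-bromo-2,4-dihydroxybenzaldehyde | O=Cc1cc(Br)c(O)cc1O | intermediate
3 | 2,4-dihydroxy-5-methoxybenzaldehyde | COc1cc(C=O)c(O)cc1O | intermediate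
4 | 5-methoxy-2,4-bis(triisopropylsilyloxy)benzaldehyde | COc1cc(C=O)c(O[Si](C(C)C)(C(C)C)C(C)C)cc1O[Si](C(C)C)(C(C)C)C(C)C | intermediate
5 | N,2-dimethoxy-N-methylacetamide | COCC(=O)N(C)OC | starting material
6 | ethynylmagnesium bromide | C#C[Mg]Br | starting material
7 | 1-methoxybut-3-yn-2-one | COCC(=O)C#C | intermediate
8 | (E)-1,4-dimethoxybut-3-en-2-one | COCC(=O)/C=C/OC | intermediate
9 | (1E,3Z)-1,4-dimethoxy-3-(trimethylsilyloxy)buta-1,3-diene | CO/C=C/C(O[Si](C)(C)C)=C/OC | intermediate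
10 | 2-Ar-3,6-dimethoxy-4-(trimethylsilyloxy)-3,6-dihydro-2H-pyran | COC1C=C(O[Si](C)(C)C)C(OC)C(c2cc(OC)c(O[Si](C(C)C)(C(C)C)C(C)C)cc2O[Si](C(C)C)(C(C)C)C(C)C)O1 | intermediate (not isolated)
11 | 2-Ar-3-methoxy-2,3-dihydro-4H-pyran-4-one | COC1C(=O)C=COC1c1cc(OC)c(O[Si](C(C)C)(C(C)C)C(C)C)cc1O[Si](C(C)C)(C(C)C)C(C)C | intermediate
12 | 2-Ar-3-methoxy-3,4-dihydro-2H-pyran-4-ol | COC1C(O)C=COC1c1cc(OC)c(O[Si](C(C)C)(C(C)C)C(C)C)cc1O[Si](C(C)C)(C(C)C)C(C)C | intermediate
13 | 2-Ar-4-(tert-butyldimethylsilyloxy)-3-methoxy-3,4-dihydro-2H-pyran | COC1C(O[Si](C)(C)C(C)(C)C)C=COC1c1cc(OC)c(O[Si](C(C)C)(C(C)C)C(C)C)cc1O[Si](C(C)C)(C(C)C)C(C)C | intermediate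
14 | diisopropyl squarate (3,4-diisopropoxycyclobut-3-ene-1,2-dione) | CC(C)OC1=C(OC(C)C)C(=O)C1=O | starting material
15 | 4-hydroxy-2,3-diisopropoxycyclobut-2-en-1-one | CC(C)OC1=C(OC(C)C)C(O)C1=O | intermediate (not isolated)
16 | 3-isopropoxycyclobut-3-ene-1,2-dione | CC(C)OC1=CC(=O)C1=O | intermediate
17 | 6-lithio derivative of 13 | [Li]C1=CC(O[Si](C)(C)C(C)(C)C)C(OC)C(c2cc(OC)c(O[Si](C(C)C)(C(C)C)C(C)C)cc2O[Si](C(C)C)(C(C)C)C(C)C)O1 | intermediate (not isolated)
18 | lithium 1-(dihydropyran-6-yl)-2-isopropoxy-4-oxocyclobut-2-en-1-olate | [Li]OC1(C(OC(C)C)=CC1=O)C1=CC(O[Si](C)(C)C(C)(C)C)C(OC)C(c2cc(OC)c(O[Si](C(C)C)(C(C)C)C(C)C)cc2O[Si](C(C)C)(C(C)C)C(C)C)O1 | intermediate (not isolated)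
19 | 4-[2-Ar-4-(tert-butyldimethylsilyloxy)-3-methoxy-3,4-dihydro-2H-pyran-6-yl]-3-isopropoxy-4-methoxycyclobut-2-en-1-one | O=C1C=C(OC(C)C)C1(OC)C1=CC(O[Si](C)(C)C(C)(C)C)C(OC)C(c2cc(OC)c(O[Si](C(C)C)(C(C)C)C(C)C)cc2O[Si](C(C)C)(C(C)C)C(C)C)O1 | intermediate
20 | (Z)-dienylketene (ketene arm cis to the dihydropyranyl group) | O=C=C/C(OC(C)C)=C(/OC)C1=CC(O[Si](C)(C)C(C)(C)C)C(OC)C(c2cc(OC)c(O[Si](C(C)C)(C(C)C)C(C)C)cc2O[Si](C(C)C)(C(C)C)C(C)C)O1 | intermediate (not isolated)
21 | 2-Ar-4-(tert-butyldimethylsilyloxy)-7-isopropoxy-3,8-dimethoxy-2,3,4,4a-tetrahydro-5H-chromen-5-one | COC1=C2OC(c3cc(OC)c(O[Si](C(C)C)(C(C)C)C(C)C)cc3O[Si](C(C)C)(C(C)C)C(C)C)C(OC)C(O[Si](C)(C)C(C)(C)C)C2C(=O)C=C1OC(C)C | intermediate (not isolated)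
22 | 2-Ar-4-(tert-butyldimethylsilyloxy)-7-isopropoxy-3,8-dimethoxychroman-5-ol | COc1cc(C2Oc3c(OC)c(OC(C)C)cc(O)c3C(O[Si](C)(C)C(C)(C)C)C2OC)c(O[Si](C(C)C)(C(C)C)C(C)C)cc1O[Si](C(C)C)(C(C)C)C(C)C | intermediate
23 | 2-Ar-4,5-bis(tert-butyldimethylsilyloxy)-7-isopropoxy-3,8-dimethoxychroman | COc1cc(C2Oc3c(OC)c(OC(C)C)cc(O[Si](C)(C)C(C)(C)C)c3C(O[Si](C)(C)C(C)(C)C)C2OC)c(O[Si](C(C)C)(C(C)C)C(C)C)cc1O[Si](C(C)C)(C(C)C)C(C)C | intermediate
24 | 2-Ar-5-(tert-butyldimethylsilyloxy)-7-isopropoxy-3,8-dimethoxychroman-4-one | COc1cc(C2Oc3c(OC)c(OC(C)C)cc(O[Si](C)(C)C(C)(C)C)c3C(=O)C2OC)c(O[Si](C(C)C)(C(C)C)C(C)C)cc1O[Si](C(C)C)(C(C)C)C(C)C | intermediate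
25 | 2-Ar-5-(tert-butyldimethylsilyloxy)-7-isopropoxy-3,8-dimethoxy-4H-chromen-4-one | COc1cc(-c2oc3c(OC)c(OC(C)C)cc(O[Si](C)(C)C(C)(C)C)c3c(=O)c2OC)c(O[Si](C(C)C)(C(C)C)C(C)C)cc1O[Si](C(C)C)(C(C)C)C(C)C | intermediate
26 | 2-(2,4-dihydroxy-5-methoxyphenyl)-5-hydroxy-7-isopropoxy-3,8-dimethoxy-4H-chromen-4-one | COc1cc(-c2oc3c(OC)c(OC(C)C)cc(O)c3c(=O)c2OC)c(O)cc1O | intermediate
27 | 5,7,2',4'-tetrahydroxy-3,8,5'-trimethoxyflavone | COc1cc(-c2oc3c(OC)c(O)cc(O)c3c(=O)c2OC)c(O)cc1O | target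

**Step count**
Total: 17 steps. Longest linear sequence: 13 steps (1, 2, 3, 7, 8, 9, 11, 12, 13, 14, 15, 16, 17).

**Steps most likely to fail**

Step 11. The base may deprotonate elsewhere than C6: on the arene ortho to the 5'-methoxy group, at the benzylic C2–H or at a silyl methyl group. Residual base may also attack the dione.
Fallback, from 13, returning at 17: benzenesulfinic acid (CH2Cl2, rt) should add across the enol ether to give the 6-(phenylsulfonyl)tetrahydropyran F1. n-BuLi at −78 °C removes the sulfone α-proton, which is far more acidic than any aryl, benzylic or vinylic C–H, and Bu3SnCl gives the α-stannyl sulfone F2. Warming with iPr2NEt in CHCl3 eliminates benzenesulfinic acid to give the 6-(tributylstannyl)dihydropyran F3. Tin–lithium exchange with n-BuLi at −78 °C then gives vinyllithium 17 without any deprotonation of the substrate, and the route continues to 19 as in step 11.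

Step 12. During heating the C4 silyloxy group next to the newly formed C5 phenol may ionise or eliminate (quinone-methide formation) or migrate, and the hydroquinone monoether may oxidise.
Fallback, from 12, returning at 24: the C4 oxygen is carried as a methyl ether, which cannot leave as silanol or migrate. NaH and MeI (THF, 0 °C) give the 3,4-dimethoxy dihydropyran F4. t-BuLi gives its 6-lithio derivative F5, addition to 16 gives the lithium alkoxide F6, and methyl triflate gives the cyclobutenone F7. Heating in toluene should give the 4-methoxychroman-5-ol F10 through the dienylketene F8 and the cyclohexadienone F9. TBSCl and imidazole give the 5-O-silyl ether F11. DDQ in wet CH2Cl2 then cleaves the benzylic methyl ether oxidatively, in the manner of a p-methoxybenzyl ether, to flavanone 24.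

Step 14. Hydride abstraction may occur at C2–H instead of C4–H, or the electron-rich aryl rings may be oxidised to quinones.
Fallback, from 22, returning at 26: the oxidative cleavage is replaced by desilylation and alcohol oxidation. Buffered HF·pyridine (pyridine, THF, 0 °C) should cleave only the alkyl silyl ether to give the chroman-4,5-diol F12. MnO2 in CH2Cl2 oxidises the benzylic alcohol to the hydrogen-bonded 5-hydroxyflavanone F13. DDQ in dioxane dehydrogenates it to the 5-hydroxyflavone F14, and TBAF with AcOH removes the two aryl silyl ethers to give 26.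

**Further compounds**
F1 | step 11 | 2-Ar-4-(tert-butyldimethylsilyloxy)-3-methoxy-6-(phenylsulfonyl)tetrahydro-2H-pyran | COC1C(O[Si](C)(C)C(C)(C)C)CC(S(=O)(=O)c2ccccc2)OC1c1cc(OC)c(O[Si](C(C)C)(C(C)C)C(C)C)cc1O[Si](C(C)C)(C(C)C)C(C)C
F2 | step 11 | 2-Ar-4-(tert-butyldimethylsilyloxy)-3-methoxy-6-(phenylsulfonyl)-6-(tributylstannyl)tetrahydro-2H-pyran | COC1C(O[Si](C)(C)C(C)(C)C)CC(S(=O)(=O)c2ccccc2)([Sn](CCCC)(CCCC)CCCC)OC1c1cc(OC)c(O[Si](C(C)C)(C(C)C)C(C)C)cc1O[Si](C(C)C)(C(C)C)C(C)C
F3 | step 11 | 2-Ar-4-(tert-butyldimethylsilyloxy)-3-methoxy-6-(tributylstannyl)-3,4-dihydro-2H-pyran | CCCC[Sn](CCCC)(CCCC)C1=CC(O[Si](C)(C)C(C)(C)C)C(OC)C(c2cc(OC)c(O[Si](C(C)C)(C(C)C)C(C)C)cc2O[Si](C(C)C)(C(C)C)C(C)C)O1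
F4 | step 12 | 2-Ar-3,4-dimethoxy-3,4-dihydro-2H-pyran | COC1C(OC)C=COC1c1cc(OC)c(O[Si](C(C)C)(C(C)C)C(C)C)cc1O[Si](C(C)C)(C(C)C)C(C)C
F5 | step 12 | 6-lithio derivative of F4 | [Li]C1=CC(OC)C(OC)C(c2cc(OC)c(O[Si](C(C)C)(C(C)C)C(C)C)cc2O[Si](C(C)C)(C(C)C)C(C)C)O1
F6 | step 12 | lithium 1-(2-Ar-3,4-dimethoxy-3,4-dihydro-2H-pyran-6-yl)-2-isopropoxy-4-oxocyclobut-2-en-1-olate | [Li]OC1(C(OC(C)C)=CC1=O)C1=CC(OC)C(OC)C(c2cc(OC)c(O[Si](C(C)C)(C(C)C)C(C)C)cc2O[Si](C(C)C)(C(C)C)C(C)C)O1
F7 | step 12 | 4-(2-Ar-3,4-dimethoxy-3,4-dihydro-2H-pyran-6-yl)-3-isopropoxy-4-methoxycyclobut-2-en-1-one | O=C1C=C(OC(C)C)C1(OC)C1=CC(OC)C(OC)C(c2cc(OC)c(O[Si](C(C)C)(C(C)C)C(C)C)cc2O[Si](C(C)C)(C(C)C)C(C)C)O1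
F8 | step 12 | (Z)-dienylketene from F7 | O=C=C/C(OC(C)C)=C(/OC)C1=CC(OC)C(OC)C(c2cc(OC)c(O[Si](C(C)C)(C(C)C)C(C)C)cc2O[Si](C(C)C)(C(C)C)C(C)C)O1
F9 | step 12 | 2-Ar-7-isopropoxy-3,4,8-trimethoxy-2,3,4,4a-tetrahydro-5H-chromen-5-one | COC1=C2OC(c3cc(OC)c(O[Si](C(C)C)(C(C)C)C(C)C)cc3O[Si](C(C)C)(C(C)C)C(C)C)C(OC)C(OC)C2C(=O)C=C1OC(C)C
F10 | step 12 | 2-Ar-7-isopropoxy-3,4,8-trimethoxychroman-5-ol | COc1cc(C2Oc3c(OC)c(OC(C)C)cc(O)c3C(OC)C2OC)c(O[Si](C(C)C)(C(C)C)C(C)C)cc1O[Si](C(C)C)(C(C)C)C(C)C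
F11 | step 12 | 2-Ar-5-(tert-butyldimethylsilyloxy)-7-isopropoxy-3,4,8-trimethoxychroman | COc1cc(C2Oc3c(OC)c(OC(C)C)cc(O[Si](C)(C)C(C)(C)C)c3C(OC)C2OC)c(O[Si](C(C)C)(C(C)C)C(C)C)cc1O[Si](C(C)C)(C(C)C)C(C)C
F12 | step 14 | 2-Ar-7-isopropoxy-3,8-dimethoxychroman-4,5-diol | COc1cc(C2Oc3c(OC)c(OC(C)C)cc(O)c3C(O)C2OC)c(O[Si](C(C)C)(C(C)C)C(C)C)cc1O[Si](C(C)C)(C(C)C)C(C)C
F13 | step 14 | 2-Ar-5-hydroxy-7-isopropoxy-3,8-dimethoxychroman-4-one | COc1cc(C2Oc3c(OC)c(OC(C)C)cc(O)c3C(=O)C2OC)c(O[Si](C(C)C)(C(C)C)C(C)C)cc1O[Si](C(C)C)(C(C)C)C(C)C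
F14 | step 14 | 2-Ar-5-hydroxy-7-isopropoxy-3,8-dimethoxy-4H-chromen-4-one | COc1cc(-c2oc3c(OC)c(OC(C)C)cc(O)c3c(=O)c2OC)c(O[Si](C(C)C)(C(C)C)C(C)C)cc1O[Si](C(C)C)(C(C)C)C(C)C
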